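**Retrosynthetic overview**

1. Rings: A = δ-lactone, B = cycloheptadiene, C and D = the two six-membered rings of the bicyclo[3.3.1]nonane (D carries the C=O, the C(OH)CH3 and the CO2Me bridgehead; the one-carbon bridge is the spiro-epoxide carbon). Ring A is opened last (lactone from a ring-B dienyl methyl ketone plus a methyl nucleophile), the epoxide goes back to a C=CH2 bridge, and the ring-B diene to a 1,3-dioxygenated cycloheptene (vinylogous ester).
2. Key disconnection: the bond between the ring-C CH2 and the methyl-bearing bridgehead carbon, made by intramolecular Michael addition of the γ-deprotonated ring-D enone, through its α-carbon, to a 2-methylenecycloheptanone. One operation closes ring C and creates the bicyclo[3.3.1]nonane, the quaternary bridgehead, the B/C methine and the C=CH2 bridge.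
3. Enabling feature: the methyl-bearing bridgehead is the α-carbon of the ring-D ketone; the neighbouring epoxide carbon is the former enone β-carbon, whose CH3 (later the epoxide CH2) supplies the γ-proton; the ring-C CH2 is β to the ring-B carbon that carries CH3 in the target and can be a C=O in the precursor.
4. Precursor: the two adjacent quaternary carbons (ester bridgehead of ring D, angular C–CH3 of ring B) by Ireland–Claisen rearrangement of a Hagemann-type ester of a cycloheptadienylmethanol; ring D by Robinson annulation on the acetoacetate; ring B by Birch reduction and dibromocarbene ring expansion of 2,4-dimethoxytoluene; absolute configuration from one CBS reduction.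
5. Order of ring formation: B, D, C (key step), epoxide, A.

Key step: step 13

Remark: 2,4-dimethoxytoluene, diketene and 2-methylpent-1-en-3-one are taken as commercial; 13, 16 and 17 are carried as epimer mixtures at the ring-D CH(CH3) carbon (13 also at the ester-bearing carbon), because both centres are planarized in steps 8 and 10.

**Route**

Step 1
Reactants: 1 2,4-dimethoxytoluene
Product: 2 1,5-dimethoxy-2-methylcyclohexa-1,4-diene
Conditions: Li, NH3 (l), THF, t-BuOH, −78 °C; then H2O
Reagents that add atoms: none
Why: Birch reduction protonates the two unsubstituted, para-related ring carbons, so both methoxy groups and the methyl group stay on the remaining double bonds and both oxygen functions of ring B are masked as enol ethers.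

Step 2
Reactants: 2 1,5-dimethoxy-2-methylcyclohexa-1,4-diene
Product: 4 2-bromo-6-methoxy-3-methylcyclohepta-2,5-dien-1-one, via dibromocyclopropane 3 (not isolated)
Conditions: CHBr3, KOt-Bu, pentane, −20 → 0 °C; then pyridine, 23 °C
Reagents that add atoms: bromoform, BrC(Br)Br
Why: electrophilic dibromocarbene should add to the more electron-rich tetrasubstituted enol ether, and methoxy-assisted electrocyclic opening of the dibromocyclopropane with O-demethylation gives the ring-expanded 2-bromoenone (dihalocarbene ring expansion of a Birch-derived enol ether), which is ring B.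

Step 3
Reactants: 4 2-bromo-6-methoxy-3-methylcyclohepta-2,5-dien-1-one
Product: 5 (S)-2-bromo-6-methoxy-3-methylcyclohepta-2,5-dien-1-ol
Conditions: (R)-1-methyl-3,3-diphenyltetrahydro-1H,3H-pyrrolo[1,2-c][1,3,2]oxazaborole (10 mol %), catecholborane, toluene, −78 °C; then aq. NaOH
Reagents that add atoms: none
Why: Corey–Bakshi–Shibata reduction in which the 2-bromoalkenyl arm acts as the large group, so the (R)-oxazaborolidine should give the (S)-carbinol, the stereocentre that later controls the absolute configuration.

Step 4
Reactants: 5 (S)-2-bromo-6-methoxy-3-methylcyclohepta-2,5-dien-1-ol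
Product: 6 tert-butyldimethylsilyl ether of 5
Conditions: t-BuMe2SiCl, imidazole, DMF, 23 °C
Reagents that add atoms: tert-butyldimethylsilyl chloride, CC(C)(C)[Si](C)(C)Cl
Why: standard silylation of a secondary allylic alcohol; the bulky silyl ether should survive the basic steps and later shield one face of ring B.

Step 5
Reactants: 6 tert-butyldimethylsilyl ether of 5
Product: 8 [(S)-7-(tert-butyldimethylsilyloxy)-5-methoxy-2-methylcyclohepta-1,4-dien-1-yl]methanol, via alkenyllithium 7 (not isolated)
Conditions: t-BuLi (2.1 equiv), Et2O, −78 °C; then CH2O (gas, from paraformaldehyde), −78 → 0 °C; H2O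
Reagents that add atoms: formaldehyde, C=O
Why: bromine–lithium exchange of the alkenyl bromide and 1,2-addition of the alkenyllithium to formaldehyde install the primary allylic alcohol whose CH2 becomes the ring-C CH2.

Step 6
Reactants: 8 [(S)-7-(tert-butyldimethylsilyloxy)-5-methoxy-2-methylcyclohepta-1,4-dien-1-yl]methanol; 9 diketene
Product: 10 acetoacetate ester of 8
Conditions: 4-(dimethylamino)pyridine (5 mol %), Et3N (cat.), CH2Cl2, 0 → 23 °C
Reagents that add atoms: none
Why: nucleophile-catalysed ring opening of diketene by the primary alcohol (acetoacetylation) needs no acid and should leave the enol ether and the silyl ether untouched.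

Step 7
Reactants: 10 acetoacetate ester of 8; 11 2-methylpent-1-en-3-one
Product: 13 2,3,5-trimethyl-4-oxocyclohex-2-ene-1-carboxylate ester of 8, via Michael adduct 12 (not isolated)
Conditions: KOt-Bu (0.3 equiv), t-BuOH/THF, 0 → 45 °C
Reagents that add atoms: none
Why: Robinson annulation, in which the acetoacetate adds to the CH2 terminus of the enone and the ethyl ketone α-carbon then condenses with the acetyl carbonyl, should give the Hagemann-type 2,3-dimethylcyclohexenone (ring D); the two stereocentres formed are planarized in steps 8 and 10.

Step 8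
Reactants: 13 2,3,5-trimethyl-4-oxocyclohex-2-ene-1-carboxylate ester of 8
Product: 16 rearranged carboxylic acid, via bis-silyl ketene acetal 14 (not isolated), via rearranged silyl ester 15 (not isolated)
Conditions: LiN(i-Pr)2 (2.4 equiv), THF, −78 °C; Me3SiCl, Et3N, −78 → 60 °C; then K2CO3, MeOH/H2O, 0 °C; NaH2PO4
Reagents that add atoms: none
Why: Ireland–Claisen rearrangement of the doubly deprotonated, silylated ester (ketone masked in situ as its silyl dienol ether), in which the allyloxy group should sit cis to the bulkier C(CH3)= branch of the ketene acetal, the chair transition state puts the angular methyl axial and the ring-B CH2 arm equatorial, and the new bond forms anti to the pseudoaxial silyloxy group, so the two adjacent quaternary centres should form with the relative and absolute configuration of the target.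

Step 9
Reactants: 16 rearranged carboxylic acid
Product: 17 methyl ester of 16
Conditions: MeI, K2CO3, DMF, 23 °C
Reagents that add atoms: iodomethane, CI
Why: SN2 O-methylation of the carboxylate, which is too hindered for esterification by acyl substitution; no stereocentre is touched.

Step 10
Reactants: 17 methyl ester of 16
Product: 18 tertiary α-hydroxy ketone
Conditions: LiN(SiMe3)2 (1.2 equiv), THF, −78 °C; 2-(phenylsulfonyl)-3-phenyloxaziridine, −78 °C; H2O
Reagents that add atoms: 2-(phenylsulfonyl)-3-phenyloxaziridine, O=S(=O)(c1ccccc1)N1OC1c1ccccc1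
Why: kinetic deprotonation of the enone at the α'-CH(CH3) carbon and oxidation of the enolate by the N-sulfonyloxaziridine, with oxygen entering anti to the pseudoaxial quaternary ring-B substituent two carbons away, should give the tertiary alcohol cis to the ester as in the target and removes the only α'-hydrogen, so the enone can later be deprotonated only at its γ-methyl group.

Step 11
Reactants: 18 tertiary α-hydroxy ketone
Product: 19 diol
Conditions: Bu4NF, THF, 0 → 23 °C
Reagents that add atoms: none
Why: fluoride cleavage of the secondary silyl ether, which has done its work once the quaternary centres are set.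

Step 12
Reactants: 19 diol
Product: 20 2-methylenecycloheptenone (key precursor)
Conditions: Dess–Martin periodinane (1,1,1-triacetoxy-1,1-dihydro-1,2-benziodoxol-3(1H)-one), NaHCO3, CH2Cl2, 0 °C; used crude
Reagents that add atoms: none
Why: Dess–Martin oxidation of the secondary allylic alcohol (the tertiary alcohol cannot be oxidized) unveils the 2-methylene ketone that serves as the Michael acceptor.

Step 13
Reactants: 20 2-methylenecycloheptenone (key precursor)
Product: 22 tricyclic vinylogous ester, via non-conjugated Michael adduct 21 (not isolated)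
Conditions: KOt-Bu (0.3 equiv), t-BuOH/THF 1:5, 0.005 M, −20 → 0 °C; AcOH
Reagents that add atoms: none
Why: KOt-Bu removes a γ-proton from the CH3 on the β-carbon of the ring-D enone (the α'-position is blocked by the tertiary carbinol), and the through-conjugated dienolate attacks through its α-carbon the exocyclic CH2 terminus of the 2-methylenecycloheptenone, which the angular quaternary carbon holds axially over that α-carbon; proton transfer gives ketone 21, which relaxes to the conjugated vinylogous ester 22. The closest known reaction type is the α-selective alkylation and Michael addition of extended enolates of Hagemann-type 2,3-dialkylcyclohexenones, here run intramolecularly. Ring C is closed in a 6-(enolexo)-endo-trig mode, which completes the bicyclo[3.3.1]nonane and leaves the former β-carbon as the C=CH2 one-carbon bridge. The new quaternary bridgehead can only form cis to the ester-bearing bridgehead because the acceptor is tethered through the axial angular carbon, and the adjacent B/C methine is set by reversible protonation α to the ketone, which puts the ring-B carbonyl carbon equatorial (exo) on the new chair and so gives the trans B/C fusion. The step needs α- rather than γ-attack of the dienolate and must not lose the methylene ketone to self-condensation: α-attack is the kinetic mode of extended enolates and is helped here by the axial tether on the neighbouring carbon, while high dilution and substoichiometric base keep the acceptor monomeric and largely un-enolized.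

Step 14
Reactants: 22 tricyclic vinylogous ester
Product: 24 transposed ring-B enone, via tertiary allylic alcohol 23 (not isolated)
Conditions: MeLi, CeCl3, THF, −78 °C; then 1 M HCl, THF, 23 °C
Reagents that add atoms: methyllithium, [Li]C; water, O
Why: Stork–Danheiser sequence, in which 1,2-addition of the organocerium reagent to the vinylogous ester carbonyl (the other ketone lies between two fully substituted carbons) and acid hydrolysis with loss of water and methanol transpose the carbonyl and place the ring-B methyl group on the new enone; the B/C methine stays under thermodynamic control.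

Step 15
Reactants: 24 transposed ring-B enone
Product: 26 enone with CH2CO2Me on the α-carbon, via deconjugated keto ester 25 (not isolated)
Conditions: KOt-Bu (2.1 equiv), t-BuOH/THF, 0 °C; BrCH2CO2Me (1.05 equiv); then 23 °C
Reagents that add atoms: methyl bromoacetate, COC(=O)CBr
Why: deconjugative α-alkylation of the thermodynamic through-conjugated potassium dienolate, followed by base-mediated return of the double bond into conjugation, should place the acetate arm on the enone α-carbon, and any epimerization of the γ-methine through the dienolate returns to the more stable equatorial arrangement.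

Step 16
Reactants: 26 enone with CH2CO2Me on the α-carbon
Product: 27 spiro-epoxide
Conditions: 3-ClC6H4CO3H, NaHCO3, CH2Cl2, 0 → 23 °C
Reagents that add atoms: 3-chloroperoxybenzoic acid, OOC(=O)c1cccc(Cl)c1
Why: peracid epoxidation of the only electron-rich, unconjugated alkene, with oxygen delivered from the open ring-D side because the axial angular methyl blocks the ring-C side and the tertiary hydroxyl can hydrogen-bond to the peracid, should give the epoxide oxygen on the ring-D side as in the target.

Step 17
Reactants: 27 spiro-epoxide
Product: 28 dienyl triflate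
Conditions: KN(SiMe3)2 (2.2 equiv), THF, −78 °C; PhNTf2, −78 → −40 °C
Reagents that add atoms: N-phenylbis(trifluoromethanesulfonimide), O=S(=O)(N(c1ccccc1)S(=O)(=O)C(F)(F)F)C(F)(F)F
Why: kinetic α'-deprotonation of the enone at the ring-B CH2 and O-triflation give the 2-triflyloxy-1,3-diene, which fixes the second ring-B double bond.

Step 18
Reactants: 28 dienyl triflate
Product: 29 dienyl methyl ketone
Conditions: Pd(PPh3)4 (5 mol %), CO (1 atm), Me4Sn, LiCl, DMF, 60 °C
Reagents that add atoms: carbon monoxide, [C-]#[O+]; tetramethylstannane, C[Sn](C)(C)C
Why: carbonylative Stille coupling of the alkenyl triflate (oxidative addition, CO insertion, methyl transfer from tin) installs the acetyl group under neutral conditions that should spare the epoxide.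

Step 19
Reactants: 29 dienyl methyl ketone
Product: 31 CNP0605450.1, via hydroxy ester 30 (not isolated)
Conditions: MeMgCl, CeCl3, THF, −78 → 23 °C; aq. NH4Cl
Reagents that add atoms: methylmagnesium chloride, C[Mg]Cl
Why: chemoselective 1,2-addition to the unhindered methyl ketone (the ring-D ketone lies between two fully substituted carbons) gives the tertiary allylic alkoxide, which should close ring A by 6-exo-trig acyl substitution on the neighbouring methyl ester without touching a stereocentre.

**Compound list**

1 | 2,4-dimethoxytoluene | COc1ccc(C)c(OC)c1 | starting material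
2 | 1,5-dimethoxy-2-methylcyclohexa-1,4-diene | COC1=C(C)CC=C(OC)C1 | intermediate
3 | 7,7-dibromo-1,3-dimethoxy-6-methylbicyclo[4.1.0]hept-3-ene (not isolated) | COC12CC(OC)=CCC1(C)C2(Br)Br | intermediate
4 | 2-bromo-6-methoxy-3-methylcyclohepta-2,5-dien-1-one | O=C1CC(OC)=CCC(C)=C1Br | intermediate
5 | (S)-2-bromo-6-methoxy-3-methylcyclohepta-2,5-dien-1-ol | O[C@H]1CC(OC)=CCC(C)=C1Br | intermediate
6 | tert-butyldimethylsilyl ether of 5 | CC(C)(C)[Si](C)(C)O[C@H]1CC(OC)=CCC(C)=C1Br | intermediate
7 | alkenyllithium from 6, lithium in place of bromine (not isolated) | [Li]C1=C(C)CC=C(OC)C[C@@H]1O[Si](C)(C)C(C)(C)C | intermediate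
8 | [(S)-7-(tert-butyldimethylsilyloxy)-5-methoxy-2-methylcyclohepta-1,4-dien-1-yl]methanol | CC(C)(C)[Si](C)(C)O[C@H]1CC(OC)=CCC(C)=C1CO | intermediate
9 | diketene (4-methyleneoxetan-2-one) | C=C1CC(=O)O1 | starting material
10 | 3-oxobutanoate (acetoacetate) ester of 8 | CC(=O)CC(=O)OCC1=C(C)CC=C(OC)C[C@@H]1O[Si](C)(C)C(C)(C)C | intermediate
11 | 2-methylpent-1-en-3-one | CCC(=O)C(C)=C | starting material
12 | 2-acetyl-4-methyl-5-oxoheptanoate ester of 8, Michael adduct (not isolated) | CC(=O)C(CC(C)C(=O)CC)C(=O)OCC1=C(C)CC=C(OC)C[C@@H]1O[Si](C)(C)C(C)(C)C | intermediate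
13 | 2,3,5-trimethyl-4-oxocyclohex-2-ene-1-carboxylate ester of 8 (epimers at C-1 and C-5 of the cyclohexenone) | CC1=C(C)C(=O)C(C)CC1C(=O)OCC2=C(C)CC=C(OC)C[C@@H]2O[Si](C)(C)C(C)(C)C | intermediate
14 | bis(trimethylsilyl) derivative of 13: silyl ketene acetal with the allyloxy group cis to the C(CH3)= branch, ring ketone as 2-silyloxy diene (not isolated) | CC1=C(O[Si](C)(C)C)C(C)=C(C)/C(C1)=C(\OCC2=C(C)CC=C(OC)C[C@@H]2O[Si](C)(C)C(C)(C)C)O[Si](C)(C)C | intermediate
15 | trimethylsilyl ester of 16 with the ring-D ketone still as trimethylsilyl dienol ether (not isolated) | C[Si](C)(C)OC(=O)[C@]1(CC(C)=C(O[Si](C)(C)C)C(C)=C1C)[C@@]2(C)CC=C(OC)C[C@H](O[Si](C)(C)C(C)(C)C)C2=C | intermediate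
16 | 2,3,5-trimethyl-4-oxocyclohex-2-ene-1-carboxylic acid bearing at C-1 the 7-silyloxy-5-methoxy-1-methyl-2-methylenecyclohept-4-en-1-yl group (quaternary centres as in the target, silyloxy trans to the new C–C bond, epimers at C-5) | OC(=O)[C@]1(CC(C)C(=O)C(C)=C1C)[C@@]2(C)CC=C(OC)C[C@H](O[Si](C)(C)C(C)(C)C)C2=C | intermediate
17 | methyl ester of 16 | COC(=O)[C@]1(CC(C)C(=O)C(C)=C1C)[C@@]2(C)CC=C(OC)C[C@H](O[Si](C)(C)C(C)(C)C)C2=C | intermediate
18 | 5-hydroxy derivative of 17 (tertiary alcohol cis to CO2Me on ring D) | COC(=O)[C@]1(C[C@@](C)(O)C(=O)C(C)=C1C)[C@@]2(C)CC=C(OC)C[C@H](O[Si](C)(C)C(C)(C)C)C2=C | intermediate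
19 | diol: 18 with the ring-B silyl ether cleaved | COC(=O)[C@]1(C[C@@](C)(O)C(=O)C(C)=C1C)[C@@]2(C)CC=C(OC)C[C@H](O)C2=C | intermediate
20 | key precursor: 19 with the ring-B carbinol oxidized to the ketone (5-methoxy-2-methylenecyclohept-4-en-1-one unit) | COC(=O)[C@]1(C[C@@](C)(O)C(=O)C(C)=C1C)[C@@]2(C)CC=C(OC)CC(=O)C2=C | intermediate
21 | first-formed Michael adduct: bicyclo[3.3.1]nonane with C=CH2 bridge, ring-B ketone and non-conjugated enol ether (not isolated) | COC(=O)[C@]12C[C@@](C)(O)C(=O)[C@](C)(C[C@H]3C(=O)CC(OC)=CC[C@@]31C)C2=C | intermediate
22 | tricyclic vinylogous ester: rings C and D as in the target except C=CH2 in place of the epoxide; ring B = 3-methoxycyclohept-2-en-1-one with C=O next to the B/C methine | COC(=O)[C@]12C[C@@](C)(O)C(=O)[C@](C)(C[C@H]3C(=O)C=C(OC)CC[C@@]31C)C2=C | intermediate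
23 | tertiary allylic alcohol from methyl addition to the ring-B carbonyl of 22 (not isolated) | COC(=O)[C@]12C[C@@](C)(O)C(=O)[C@](C)(C[C@H]3C(C)(O)C=C(OC)CC[C@@]31C)C2=C | intermediate
24 | transposed enone: ring B = 3-methylcyclohept-2-en-1-one with the methyl-bearing carbon next to the B/C methine | COC(=O)[C@]12C[C@@](C)(O)C(=O)[C@](C)(C[C@H]3C(C)=CC(=O)CC[C@@]31C)C2=C | intermediate
25 | α-alkylated, deconjugated ketone with exocyclic methylene in ring B (not isolated) | COC(=O)[C@]12C[C@@](C)(O)C(=O)[C@](C)(C[C@H]3C(=C)C(CC(=O)OC)C(=O)CC[C@@]31C)C2=C | intermediate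
26 | ring-B enone bearing CH2CO2Me on the α-carbon | COC(=O)[C@]12C[C@@](C)(O)C(=O)[C@](C)(C[C@H]3C(C)=C(CC(=O)OC)C(=O)CC[C@@]31C)C2=C | intermediate
27 | spiro-epoxide of 26 (epoxide oxygen on the ring-D side) | COC(=O)[C@]12C[C@@](C)(O)C(=O)[C@](C)(C[C@H]3C(C)=C(CC(=O)OC)C(=O)CC[C@@]31C)[C@]21CO1 | intermediate
28 | dienyl triflate from the ring-B ketone of 27 | COC(=O)[C@]12C[C@@](C)(O)C(=O)[C@](C)(C[C@H]3C(C)=C(CC(=O)OC)C(OS(=O)(=O)C(F)(F)F)=CC[C@@]31C)[C@]21CO1 | intermediate
29 | dienyl methyl ketone (acetyl in place of the triflate) | COC(=O)[C@]12C[C@@](C)(O)C(=O)[C@](C)(C[C@H]3C(C)=C(CC(=O)OC)C(C(C)=O)=CC[C@@]31C)[C@]21CO1 | intermediate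
30 | hydroxy ester: 2-hydroxyprop-2-yl in place of acetyl (not isolated) | COC(=O)[C@]12C[C@@](C)(O)C(=O)[C@](C)(C[C@H]3C(C)=C(CC(=O)OC)C(C(C)(C)O)=CC[C@@]31C)[C@]21CO1 | intermediate
31 | CNP0605450.1 | COC(=O)[C@]12C[C@@](C)(O)C(=O)[C@](C)(C[C@H]3C(C)=C4CC(=O)OC(C)(C)C4=CC[C@@]31C)[C@]21CO1 | target

**Totals and risks**

Total step count: 19. Longest linear sequence: 19 steps (from 1; 9 and 11 enter as purchased reagents).

Steps most likely to fail:

Step 13. The dienolate may bond through its exocyclic γ-carbon (fused instead of bridged ring), or the methylene ketone may be lost by self-condensation before it cyclizes. The fallback replaces the reversible conjugate addition by an irreversible allylic alkylation, where extended enolates react at the α-carbon. It sets out from diol 19: methyl chloroformate and pyridine should acylate only the secondary allylic hydroxyl to give the methyl carbonate F1. Pd(PPh3)4 with LiN(SiMe3)2 (zerovalent palladium ionizes the carbonate; the lithium dienolate attacks the CH2 terminus of the allyl complex through its α-carbon) should give the bridged enol ether F2. Aqueous HCl should hydrolyse the enol ether and move the ring-B double bond into conjugation to give the cycloheptenone F3, with the B/C methine under thermodynamic control. Me2CuLi followed by methyl bromoacetate should give the keto ester F4, and dehydrogenation with 2-iodoxybenzoic acid should lead to 26, where the route is rejoined.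

Step 8. Dianion formation may be incomplete, the ketene acetal may form with the other geometry or react through a boat (wrong epimer at the ester-bearing carbon), or the rearrangement may stall at the tetrasubstituted alkene terminus. The fallback sets the angular quaternary carbon first by a less demanding acetate Claisen and builds ring D afterwards. It sets out from alcohol 8: Johnson–Claisen rearrangement with MeC(OMe)3 (cat. EtCO2H, 140 °C) should give the γ,δ-unsaturated ester F5, with bond formation anti to the silyloxy group. LiN(i-Pr)2 and N-methoxy-N-methylacetamide should give the β-keto ester F6. KOt-Bu-mediated Robinson annulation with 11, through the Michael adduct F7, comes back to the route at 17. The ester-bearing carbon is then set without chair control, so its epimers would have to be separated.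

Step 15. Alkylation may run through the cross-conjugated α'-enolate (at the ring-B CH2 next to the ketone) or occur twice. The fallback makes the bond by cross-coupling before the carbonyl transposition. It sets out from 22: N-bromosuccinimide should give the bromo vinylogous ester F8. Negishi coupling with BrZnCH2CO2Me (Pd2(dba)3, P(t-Bu)3) should give the ester F9. MeLi/CeCl3 at −78 °C and then aqueous HCl, through the tertiary alcohol F10, come back to the route at 26.

Further compounds
F1 | step 13 | methyl carbonate of the secondary ring-B alcohol of 19 | COC(=O)[C@]1(C[C@@](C)(O)C(=O)C(C)=C1C)[C@@]2(C)CC=C(OC)C[C@H](OC(=O)OC)C2=C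
F2 | step 13 | bridged allylation product: bicyclo[3.3.1]nonane with C=CH2 bridge, ring B = 1-methoxycyclohepta-1,4-diene | COC(=O)[C@]12C[C@@](C)(O)C(=O)[C@](C)(CC3=CCC(OC)=CC[C@@]31C)C2=C
F3 | step 13 | ring-B cyclohept-2-en-1-one with the β-carbon next to the B/C methine | COC(=O)[C@]12C[C@@](C)(O)C(=O)[C@](C)(C[C@H]3C=CC(=O)CC[C@@]31C)C2=C
F4 | step 13 | ring-B ketone with β-methyl and α-CH2CO2Me | COC(=O)[C@]12C[C@@](C)(O)C(=O)[C@](C)(C[C@H]3C(C)C(CC(=O)OC)C(=O)CC[C@@]31C)C2=C
F5 | step 8 | methyl 2-[7-(tert-butyldimethylsilyloxy)-5-methoxy-1-methyl-2-methylenecyclohept-4-en-1-yl]acetate | COC(=O)C[C@@]1(C)CC=C(OC)C[C@H](O[Si](C)(C)C(C)(C)C)C1=C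
F6 | step 8 | α-acetyl derivative of F5 (β-keto ester) | COC(=O)C(C(C)=O)[C@@]1(C)CC=C(OC)C[C@H](O[Si](C)(C)C(C)(C)C)C1=C
F7 | step 8 | Michael adduct of F6 with 11 (not isolated) | COC(=O)C(CC(C)C(=O)CC)(C(C)=O)[C@@]1(C)CC=C(OC)C[C@H](O[Si](C)(C)C(C)(C)C)C1=C
F8 | step 15 | α-bromo vinylogous ester from 22 | COC(=O)[C@]12C[C@@](C)(O)C(=O)[C@](C)(C[C@H]3C(=O)C(Br)=C(OC)CC[C@@]31C)C2=C
F9 | step 15 | vinylogous ester with CH2CO2Me on the α-carbon | COC(=O)[C@]12C[C@@](C)(O)C(=O)[C@](C)(C[C@H]3C(=O)C(CC(=O)OC)=C(OC)CC[C@@]31C)C2=C
F10 | step 15 | tertiary allylic alcohol from methyl addition to F9 (not isolated) | COC(=O)[C@]12C[C@@](C)(O)C(=O)[C@](C)(C[C@H]3C(C)(O)C(CC(=O)OC)=C(OC)CC[C@@]31C)C2=C
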